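**Retrosynthetic overview**
Ring numbering used throughout: C1 ketone, C2 (bears C7H2OH), C3 alkene CH, C4 propionyloxy carbon, C5 isopropyl carbon, C6 enoyloxy carbon.
Feature: on the single six-membered carbocycle the oxygens on C1 and C4 are para to each other, as are C7 (on C2) and isopropyl (on C5). The ring is therefore a dearomatised hydroquinone of the p-cymene series, and the third ring oxygen (C6) lies β to a carbonyl placed at C4.
Disconnections, backwards: the silyl ethers and the C1 dimethyl ketal; the acyl–O bonds at C6 and C4; C4–H (bulky hydride on a C4 enone); C5–H (reductive cleavage of C5–O in a C5/C6 oxirane); both oxirane C–O bonds (enantioselective nucleophilic epoxidation of the C4-keto, C1-ketal dienone); C1–OMe (oxidative dearomatisation of a 4-methoxyphenol).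
Ring order: the carbocycle is the benzene ring of 2-isopropylphenol and is never rebuilt. The oxirane is the only ring closed (step 8), and it is opened again in step 9 once C6 holds its configuration.
The E-enoic acid side chain comes from a stabilised-ylide Wittig reaction and is attached last but one.

Key step: step 8

Assumption: whichever of the two pseudoenantiomeric cinchona salts opens the C6 face that leads to the (1S,6R) epoxide is used.
Remark: no hydroxyl-directed borohydride is used at C4, because an equatorial C6–O bond is antiperiplanar to C5–C4 and cannot reach the carbonyl, so reagent approach control delivers the same anti-1,3-diol. C6 is acylated only after C4 is reduced, since a β-acyloxy ketone would eliminate.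

Step 1
Reactants: 1 2-(propan-2-yl)phenol
Product: 2 4-bromo-2-(propan-2-yl)phenol
Conditions: NBS, MeCN, 0 °C
Reagents that add atoms: N-bromosuccinimide, O=C1CCC(=O)N1Br
Why: Electrophilic aromatic bromination, in which the hydroxyl group directs para, one ortho site is blocked by isopropyl and the other is the slower position under these mild conditions.

Step 2
Reactants: 2 4-bromo-2-(propan-2-yl)phenol
Product: 3 4-methoxy-2-(propan-2-yl)phenol
Conditions: NaOMe (excess), CuI (10 mol%), DMF–MeOH, 110 °C; then dil. HCl
Reagents that add atoms: sodium methoxide, C[O-].[Na+]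
Why: Copper-catalysed Ullmann-type methoxylation of an aryl bromide, a reaction established for 2-alkyl-4-bromophenols as their phenoxides, places methoxy para to hydroxyl without regiochemical ambiguity.

Step 3
Reactants: 3 4-methoxy-2-(propan-2-yl)phenol
Product: 4 4-methoxy-2-(propan-2-yl)phenyl acetate
Conditions: Ac2O, pyridine, DMAP (cat.), CH2Cl2, rt
Reagents that add atoms: acetic anhydride, CC(=O)OC(C)=O
Why: O-Acetylation turns the strongest donor into a weak one, so that methoxy alone steers the next substitution.

Step 4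
Reactants: 4 4-methoxy-2-(propan-2-yl)phenyl acetate; 5 dichloromethyl methyl ether
Product: 7 5-formyl-4-methoxy-2-(propan-2-yl)phenyl acetate, via chloro(methoxy)methyl arene 6 (not isolated)
Conditions: TiCl4 (2.5 equiv), CH2Cl2, −10 to 0 °C; then ice–water
Reagents that add atoms: dichloromethyl methyl ether (5), COC(Cl)Cl; water, O
Why: Rieche formylation (Friedel–Crafts type) attacks the carbon ortho to methoxy and para to isopropyl, because the other ortho site is wedged between methoxy and isopropyl and the site beside the TiCl4-bound acetate is deactivated, and water then hydrolyses the chloro ether to the aldehyde.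

Step 5
Reactants: 7 5-formyl-4-methoxy-2-(propan-2-yl)phenyl acetate
Product: 8 5-(hydroxymethyl)-4-methoxy-2-(propan-2-yl)phenol
Conditions: LiAlH4, THF, 0 °C; then sat. aq. NH4Cl
Reagents that add atoms: none
Why: Hydride reduction with LiAlH4 takes the aldehyde to the benzylic alcohol and cleaves the aryl acetate in one operation, which saves separate reduction and deacylation steps.

Step 6
Reactants: 8 5-(hydroxymethyl)-4-methoxy-2-(propan-2-yl)phenol
Product: 9 5-(hydroxymethyl)-4,4-dimethoxy-2-(propan-2-yl)cyclohexa-2,5-dien-1-one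
Conditions: PhI(OAc)2 (1.05 equiv), MeOH, 0 °C
Reagents that add atoms: methanol, CO
Why: Oxidative dearomatisation of a 4-methoxyphenol, by phenol exchange at iodine, loss of iodobenzene and capture of the para carbon by methanol, gives the p-quinone monoketal with the ketone at C4 and the ketal at C1 by construction, and the primary alcohol is not oxidised at this temperature.

Step 7
Reactants: 9 5-(hydroxymethyl)-4,4-dimethoxy-2-(propan-2-yl)cyclohexa-2,5-dien-1-one
Product: 10 5-({[tert-butyl(dimethyl)silyl]oxy}methyl)-4,4-dimethoxy-2-(propan-2-yl)cyclohexa-2,5-dien-1-one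
Conditions: TBSCl, imidazole, CH2Cl2, 0 °C to rt
Reagents that add atoms: tert-butyl(chloro)dimethylsilane, CC(C)(C)[Si](C)(C)Cl
Why: Standard silylation of the only hydroxyl group ensures that no alkoxide can steer or intercept the peroxide in the next step.

Step 8
Reactants: 10 5-({[tert-butyl(dimethyl)silyl]oxy}methyl)-4,4-dimethoxy-2-(propan-2-yl)cyclohexa-2,5-dien-1-one
Product: 11 (1S,6R)-4-({[tert-butyl(dimethyl)silyl]oxy}methyl)-5,5-dimethoxy-1-(propan-2-yl)-7-oxabicyclo[4.1.0]hept-3-en-2-one
Conditions: t-BuOOH (5.5 M in decane), 1 M aq. NaOH, N-benzylcinchoninium or N-benzylcinchonidinium chloride (10 mol%, the pseudoenantiomer that gives the drawn configuration), toluene, 0 °C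
Reagents that add atoms: tert-butyl hydroperoxide, CC(C)(C)OO
Why: This is a Weitz–Scheffer epoxidation under chiral phase-transfer catalysis, a reaction type already established for p-quinone monoketals: the tert-butyl peroxide anion enters the toluene phase as the ion pair of the cinchona-derived cation, adds in conjugate fashion to C6, and the resulting C4 enolate attacks the inner peroxide oxygen through C5 while tert-butoxide leaves. The oxirane therefore closes in a 3-exo-tet mode, with the breaking O–O bond outside the new ring. C6 is set in the addition event by the chiral cation, which sits on one face of the flat dienone and leaves the other open to the paired peroxide; C5 has no freedom of its own, because an oxirane fused to a six-membered ring can only be cis, so it copies C6. The step needs site selectivity between the two enone alkenes, and the substrate supplies it: C6 is a β-CH, whereas the other β-carbon, C2, carries the silyloxymethyl group and would have to become a fully substituted centre beside the ketal carbon. It also needs a substrate that tolerates aqueous base, which holds because the dienone has no enolisable hydrogen, the hydroxyl is silylated and the ketal is base-stable; a second epoxidation is held back by the same hindrance at C2.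

Step 9
Reactants: 11 (1S,6R)-4-({[tert-butyl(dimethyl)silyl]oxy}methyl)-5,5-dimethoxy-1-(propan-2-yl)-7-oxabicyclo[4.1.0]hept-3-en-2-one
Product: 12 (5R)-3-({[tert-butyl(dimethyl)silyl]oxy}methyl)-5-hydroxy-4,4-dimethoxy-6-(propan-2-yl)cyclohex-2-en-1-one, pair of epimers at the isopropyl carbon (route atom C5)
Conditions: SmI2 (2.1 equiv), THF–MeOH, −90 °C; then pH 7 phosphate buffer
Reagents that add atoms: none
Why: In this reductive opening of an α,β-epoxy ketone by SmI2, two single-electron transfers through the C4 ketyl break the C5–O bond aligned with the carbonyl π system, C6–O and its configuration stay untouched, methanol protonates the samarium enolate at C5 without reliable facial bias (hence the epimer pair), and the low temperature and near-stoichiometric reductant keep the remaining enone and its γ-methoxy groups from being reduced.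

Step 10
Reactants: 12 (5R)-3-({[tert-butyl(dimethyl)silyl]oxy}methyl)-5-hydroxy-4,4-dimethoxy-6-(propan-2-yl)cyclohex-2-en-1-one (epimer pair)
Product: 13 (5R,6R)-3-({[tert-butyl(dimethyl)silyl]oxy}methyl)-5-hydroxy-4,4-dimethoxy-6-(propan-2-yl)cyclohex-2-en-1-one (isopropyl trans to hydroxyl)
Conditions: DBU (0.2 equiv), toluene, rt; cis epimer separated and resubmitted
Reagents that add atoms: none
Why: In this base-mediated epimerisation through the C4 enolate, only C5 is both acidic and stereogenic, the trans isomer holds isopropyl and hydroxyl equatorial on the sofa-shaped cyclohexenone and should be the lower in energy, and a catalytic amidine in an aprotic solvent is too weak to expel hydroxide (E1cB back to 10) or to trigger retro-aldol opening at a useful rate.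

Step 11
Reactants: 13 (5R,6R)-3-({[tert-butyl(dimethyl)silyl]oxy}methyl)-5-hydroxy-4,4-dimethoxy-6-(propan-2-yl)cyclohex-2-en-1-one
Product: 14 (1R,2S,3S)-5-({[tert-butyl(dimethyl)silyl]oxy}methyl)-6,6-dimethoxy-2-(propan-2-yl)cyclohex-4-ene-1,3-diol
Conditions: LiBH(s-Bu)3 (2.5 equiv), THF, −78 °C; then H2O
Reagents that add atoms: none
Why: In this reagent-approach-controlled 1,2-reduction the bulky trialkylborohydride takes the equatorial trajectory on the face that carries only the axial C5–H, away from the isopropyl methyls and the axial C6–H, which puts the new C4 hydroxyl axial, cis to isopropyl and anti to the C6 hydroxyl (C4 S), while conjugate reduction is shut off because the β-carbon C2 is fully substituted and adjoins the ketal carbon.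

Step 12
Reactants: 14 (1R,2S,3S)-5-({[tert-butyl(dimethyl)silyl]oxy}methyl)-6,6-dimethoxy-2-(propan-2-yl)cyclohex-4-ene-1,3-diol
Product: 15 (1S,5R,6R)-3-({[tert-butyl(dimethyl)silyl]oxy}methyl)-5-hydroxy-4,4-dimethoxy-6-(propan-2-yl)cyclohex-2-en-1-yl propanoate
Conditions: (EtCO)2O (1.1 equiv), Et3N, DMAP (cat.), CH2Cl2, −20 °C
Reagents that add atoms: propionic anhydride, CCC(=O)OC(=O)CC
Why: This site-selective acylation relies on the allylic C4 hydroxyl having a planar CH neighbour while the C6 hydroxyl is flanked by the quaternary ketal carbon and the isopropyl-bearing carbon, and the anti-1,3 relation of the two oxygens rules out later acyl migration.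

Step 13
Reactants: 16 {[tert-butyl(dimethyl)silyl]oxy}acetaldehyde; 17 ethyl 2-(triphenyl-λ5-phosphanylidene)propanoate
Product: 18 ethyl (2E)-4-{[tert-butyl(dimethyl)silyl]oxy}-2-methylbut-2-enoate
Conditions: CH2Cl2, rt
Reagents that add atoms: ethyl 2-(triphenyl-λ5-phosphanylidene)propanoate (17), CCOC(=O)C(C)=P(c1ccccc1)(c1ccccc1)c1ccccc1
Why: Wittig olefination with a stabilised, α-branched ylide should give the E-trisubstituted enoate, with the ester trans to the silyloxymethyl group.

Step 14
Reactants: 18 ethyl (2E)-4-{[tert-butyl(dimethyl)silyl]oxy}-2-methylbut-2-enoate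
Product: 19 (2E)-4-{[tert-butyl(dimethyl)silyl]oxy}-2-methylbut-2-enoic acid
Conditions: LiOH, THF–MeOH–H2O, rt; then 1 M HCl to pH 4, 0 °C
Reagents that add atoms: lithium hydroxide, [Li+].[OH-]
Why: Ester saponification leaves the primary silyl ether and the alkene geometry unaffected by LiOH and by a short, cold, mildly acidic work-up.

Step 15
Reactants: 15 (1S,5R,6R)-3-({[tert-butyl(dimethyl)silyl]oxy}methyl)-5-hydroxy-4,4-dimethoxy-6-(propan-2-yl)cyclohex-2-en-1-yl propanoate; 19 (2E)-4-{[tert-butyl(dimethyl)silyl]oxy}-2-methylbut-2-enoic acid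
Product: 21 (1S,5R,6S)-3-({[tert-butyl(dimethyl)silyl]oxy}methyl)-5-{[(2E)-4-{[tert-butyl(dimethyl)silyl]oxy}-2-methylbut-2-enoyl]oxy}-4,4-dimethoxy-6-(propan-2-yl)cyclohex-2-en-1-yl propanoate, via mixed trichlorobenzoic anhydride 20 (not isolated)
Conditions: 19, 2,4,6-Cl3C6H2COCl, Et3N, toluene, rt; then 15, DMAP, toluene, rt to 50 °C
Reagents that add atoms: (2E)-4-{[tert-butyl(dimethyl)silyl]oxy}-2-methylbut-2-enoic acid (19), OC(=O)/C(C)=C/CO[Si](C)(C)C(C)(C)C; 2,4,6-trichlorobenzoyl chloride (atoms stay only in 20), O=C(Cl)c1c(Cl)cc(Cl)cc1Cl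
Why: In this Yamaguchi esterification DMAP attacks the less hindered enoyl carbonyl of the mixed anhydride, the acylpyridinium ion acylates the crowded C6 hydroxyl with the C6–O bond intact (retention), and the E-alkene is the stable geometry and should not drift.

Step 16
Reactants: 21 (1S,5R,6S)-3-({[tert-butyl(dimethyl)silyl]oxy}methyl)-5-{[(2E)-4-{[tert-butyl(dimethyl)silyl]oxy}-2-methylbut-2-enoyl]oxy}-4,4-dimethoxy-6-(propan-2-yl)cyclohex-2-en-1-yl propanoate
Product: 23 (1S,5R,6S)-3-(hydroxymethyl)-5-{[(2E)-4-hydroxy-2-methylbut-2-enoyl]oxy}-4-oxo-6-(propan-2-yl)cyclohex-2-en-1-yl propanoate, via bis-desilylated dimethyl ketal 22 (not isolated)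
Conditions: 48% aq. HF, MeCN, 0 °C to rt
Reagents that add atoms: water, O
Why: In this acidic global deprotection HF cleaves both primary silyl ethers, the aqueous acid hydrolyses the allylic dimethyl ketal through a conjugated oxocarbenium ion, both esters survive, and C6 (now α to the ketone) is not at risk because its equatorial acyloxy group is the stable arrangement, the axial epimer being syn-diaxial to the C4 propionate.

**Compound list**
1 | 2-(propan-2-yl)phenol | CC(C)c1ccccc1O | starting material
2 | 4-bromo-2-(propan-2-yl)phenol | CC(C)c1cc(Br)ccc1O | intermediate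
3 | 4-methoxy-2-(propan-2-yl)phenol | CC(C)c1cc(OC)ccc1O | intermediate
4 | 4-methoxy-2-(propan-2-yl)phenyl acetate | CC(C)c1cc(OC)ccc1OC(C)=O | intermediate
5 | dichloromethyl methyl ether | COC(Cl)Cl | starting material
6 | 5-[chloro(methoxy)methyl]-4-methoxy-2-(propan-2-yl)phenyl acetate | CC(C)c1cc(OC)c(C(Cl)OC)cc1OC(C)=O | intermediate
7 | 5-formyl-4-methoxy-2-(propan-2-yl)phenyl acetate | CC(C)c1cc(OC)c(C=O)cc1OC(C)=O | intermediate
8 | 5-(hydroxymethyl)-4-methoxy-2-(propan-2-yl)phenol | CC(C)c1cc(OC)c(CO)cc1O | intermediate
9 | 5-(hydroxymethyl)-4,4-dimethoxy-2-(propan-2-yl)cyclohexa-2,5-dien-1-one | CC(C)C1=CC(OC)(OC)C(CO)=CC1=O | intermediate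
10 | 5-({[tert-butyl(dimethyl)silyl]oxy}methyl)-4,4-dimethoxy-2-(propan-2-yl)cyclohexa-2,5-dien-1-one | CC(C)C1=CC(OC)(OC)C(CO[Si](C)(C)C(C)(C)C)=CC1=O | intermediate
11 | (1S,6R)-4-({[tert-butyl(dimethyl)silyl]oxy}methyl)-5,5-dimethoxy-1-(propan-2-yl)-7-oxabicyclo[4.1.0]hept-3-en-2-one | O=C1C=C(CO[Si](C)(C)C(C)(C)C)C(OC)(OC)[C@@H]2O[C@]12C(C)C | intermediate
12 | (5R)-3-({[tert-butyl(dimethyl)silyl]oxy}methyl)-5-hydroxy-4,4-dimethoxy-6-(propan-2-yl)cyclohex-2-en-1-one, epimer pair at the isopropyl carbon | O=C1C=C(CO[Si](C)(C)C(C)(C)C)C(OC)(OC)[C@H](O)C1C(C)C | intermediate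
13 | (5R,6R)-3-({[tert-butyl(dimethyl)silyl]oxy}methyl)-5-hydroxy-4,4-dimethoxy-6-(propan-2-yl)cyclohex-2-en-1-one | O=C1C=C(CO[Si](C)(C)C(C)(C)C)C(OC)(OC)[C@H](O)[C@H]1C(C)C | intermediate
14 | (1R,2S,3S)-5-({[tert-butyl(dimethyl)silyl]oxy}methyl)-6,6-dimethoxy-2-(propan-2-yl)cyclohex-4-ene-1,3-diol | O[C@H]1C=C(CO[Si](C)(C)C(C)(C)C)C(OC)(OC)[C@H](O)[C@H]1C(C)C | intermediate
15 | (1S,5R,6R)-3-({[tert-butyl(dimethyl)silyl]oxy}methyl)-5-hydroxy-4,4-dimethoxy-6-(propan-2-yl)cyclohex-2-en-1-yl propanoate | CCC(=O)O[C@H]1C=C(CO[Si](C)(C)C(C)(C)C)C(OC)(OC)[C@H](O)[C@H]1C(C)C | intermediate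
16 | {[tert-butyl(dimethyl)silyl]oxy}acetaldehyde | O=CCO[Si](C)(C)C(C)(C)C | starting material
17 | ethyl 2-(triphenyl-λ5-phosphanylidene)propanoate | CCOC(=O)C(C)=P(c1ccccc1)(c1ccccc1)c1ccccc1 | starting material
18 | ethyl (2E)-4-{[tert-butyl(dimethyl)silyl]oxy}-2-methylbut-2-enoate | CCOC(=O)/C(C)=C/CO[Si](C)(C)C(C)(C)C | intermediate
19 | (2E)-4-{[tert-butyl(dimethyl)silyl]oxy}-2-methylbut-2-enoic acid | OC(=O)/C(C)=C/CO[Si](C)(C)C(C)(C)C | intermediate
20 | (2E)-4-{[tert-butyl(dimethyl)silyl]oxy}-2-methylbut-2-enoic 2,4,6-trichlorobenzoic anhydride | O=C(OC(=O)c1c(Cl)cc(Cl)cc1Cl)/C(C)=C/CO[Si](C)(C)C(C)(C)C | intermediate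
21 | (1S,5R,6S)-3-({[tert-butyl(dimethyl)silyl]oxy}methyl)-5-{[(2E)-4-{[tert-butyl(dimethyl)silyl]oxy}-2-methylbut-2-enoyl]oxy}-4,4-dimethoxy-6-(propan-2-yl)cyclohex-2-en-1-yl propanoate | CCC(=O)O[C@H]1C=C(CO[Si](C)(C)C(C)(C)C)C(OC)(OC)[C@H](OC(=O)/C(C)=C/CO[Si](C)(C)C(C)(C)C)[C@H]1C(C)C | intermediate
22 | (1S,5R,6S)-3-(hydroxymethyl)-5-{[(2E)-4-hydroxy-2-methylbut-2-enoyl]oxy}-4,4-dimethoxy-6-(propan-2-yl)cyclohex-2-en-1-yl propanoate | CCC(=O)O[C@H]1C=C(CO)C(OC)(OC)[C@H](OC(=O)/C(C)=C/CO)[C@H]1C(C)C | intermediate
23 | (1S,5R,6S)-3-(hydroxymethyl)-5-{[(2E)-4-hydroxy-2-methylbut-2-enoyl]oxy}-4-oxo-6-(propan-2-yl)cyclohex-2-en-1-yl propanoate (CNP0285949.1) | CCC(=O)O[C@H]1C=C(CO)C(=O)[C@H](OC(=O)/C(C)=C/CO)[C@H]1C(C)C | target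

**Step count and risks**
Total step count: 16. Longest linear sequence: 14 (steps 1–12, 15 and 16). The side chain takes 2 steps (13 and 14).

Most likely to fail, first: step 8. The conjugate addition may be sluggish, because the reacting alkene lies beside the ketal carbon and carries an α-isopropyl group. The ammonium ion may also shield one dienone face incompletely, which would lower conversion and erode enantiomeric purity. The fallback replaces asymmetric catalysis with a resolution. It sets out from 10, which is epoxidised without a chiral salt (t-BuOOH, DBU, CH2Cl2) to the racemic epoxy ketone F1. The operations of steps 9 to 11, applied unchanged, lead through the racemic hydroxy ketone epimer pair F2 and the racemic trans-hydroxy ketone F3 to the racemic diol F4. An acylative kinetic resolution of F4 follows, using propionic anhydride, i-Pr2NEt and the chiral isothiourea benzotetramisole (antipode chosen by trial) in CHCl3 at 0 °C. It should propionylate the (1R,2S,3S) enantiomer at the allylic C4 hydroxyl, so the route is rejoined at 15. The antipodal diol F5 stays unacylated and is separated.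

Second: step 10. The equilibrium may lie too little on the trans side, because an axial C6 hydroxyl meets no syn-axial hydrogen on the sofa-shaped enone. Long exposure to base may also cause slow loss of water or retro-aldol opening. The fallback replaces substrate thermodynamics with catalyst control. It sets out from 12, whose epimer pair is hydrogenated directly with RuCl2[(R)-binap][(S,S)-dpen] and a catalytic base (t-BuOK, or K2CO3 if elimination shows) in i-PrOH under H2 (8 atm) at rt. This is a Noyori asymmetric hydrogenation run as a dynamic kinetic resolution. The base interconverts the C5 epimers, the catalyst reduces C=O and not C=C, and it takes the epimer and carbonyl face that give the C4/C5-cis alcohol, as with 2-isopropylcyclohexanone. The catalyst antipode is confirmed by trial. The route is rejoined at 14, and steps 10 and 11 are both bypassed.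

Third: step 11. Competing axial hydride attack would give the C4 epimer, and some conjugate reduction cannot be excluded. The site selectivity of the following acylation also depends on this diol. The fallback accepts the opposite facial outcome and inverts it. It sets out from 13, where Luche reduction (NaBH4, CeCl3·7H2O, MeOH, −78 °C) should deliver hydride axially and give the equatorial C4-epimeric diol F6. A Mitsunobu reaction with propionic acid (PPh3, DIAD, toluene, 0 °C to rt) then displaces the activated allylic C4 oxygen with inversion. The neopentyl-like C6 hydroxyl is too hindered to react. Configuration and propionate are thus installed together, and the route is rejoined at 15.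

**Further compounds**
F1 | step 8 | racemic 4-({[tert-butyl(dimethyl)silyl]oxy}methyl)-5,5-dimethoxy-1-(propan-2-yl)-7-oxabicyclo[4.1.0]hept-3-en-2-one | O=C1C=C(CO[Si](C)(C)C(C)(C)C)C(OC)(OC)C2OC12C(C)C
F2 | step 8 | racemic 3-({[tert-butyl(dimethyl)silyl]oxy}methyl)-5-hydroxy-4,4-dimethoxy-6-(propan-2-yl)cyclohex-2-en-1-one, cis and trans | O=C1C=C(CO[Si](C)(C)C(C)(C)C)C(OC)(OC)C(O)C1C(C)C
F3 | step 8 | racemic trans-3-({[tert-butyl(dimethyl)silyl]oxy}methyl)-5-hydroxy-4,4-dimethoxy-6-(propan-2-yl)cyclohex-2-en-1-one, (5R,6R) plus (5S,6S) | O=C1C=C(CO[Si](C)(C)C(C)(C)C)C(OC)(OC)[C@H](O)[C@H]1C(C)C.O=C1C=C(CO[Si](C)(C)C(C)(C)C)C(OC)(OC)[C@@H](O)[C@@H]1C(C)C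
F4 | step 8 | racemic 5-({[tert-butyl(dimethyl)silyl]oxy}methyl)-6,6-dimethoxy-2-(propan-2-yl)cyclohex-4-ene-1,3-diol, (1R,2S,3S) plus (1S,2R,3R) | O[C@H]1C=C(CO[Si](C)(C)C(C)(C)C)C(OC)(OC)[C@H](O)[C@H]1C(C)C.O[C@@H]1C=C(CO[Si](C)(C)C(C)(C)C)C(OC)(OC)[C@@H](O)[C@@H]1C(C)C
F5 | step 8 | (1S,2R,3R)-5-({[tert-butyl(dimethyl)silyl]oxy}methyl)-6,6-dimethoxy-2-(propan-2-yl)cyclohex-4-ene-1,3-diol | O[C@@H]1C=C(CO[Si](C)(C)C(C)(C)C)C(OC)(OC)[C@@H](O)[C@@H]1C(C)C
F0 | step 10 | none | none
F6 | step 11 | (1R,2S,3R)-5-({[tert-butyl(dimethyl)silyl]oxy}methyl)-6,6-dimethoxy-2-(propan-2-yl)cyclohex-4-ene-1,3-diol | O[C@@H]1C=C(CO[Si](C)(C)C(C)(C)C)C(OC)(OC)[C@H](O)[C@H]1C(C)C
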